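**Retrosynthetic overview**
- The quinone is made last, by oxidative demethylation of a (3S)-isoflavan. Only ring B of that isoflavan carries a free OH (para to an OMe), so the equally electron-rich ring A is left alone.
- C3 is set by Ir-catalysed asymmetric hydrogenation of the corresponding isoflav-3-ene (3-aryl-2H-chromene).
- The pyran is the only ring formed. It is closed by ring-closing metathesis of an o-propenylaryl 2-arylallyl ether.
- The diene comes from a Mitsunobu union of a ring-A propenylphenol with a ring-B 2-arylallyl alcohol.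
- Both halves start from 2,3,4-trimethoxybenzaldehyde: A by Dakin, allylation, Claisen and isomerisation; B by bromination, Dakin, benzylation and borylation/Suzuki.

Assumption: the facial sense of the Ir catalyst in step 11 is taken from the hydrogenation of dehydroequol ethers to (S)-equol ethers, which have the same spatial arrangement and CIP order at C3. Both ligand enantiomers are sold; the one giving (S) is used and checked by chiral HPLC and CD against the natural product.

**Step 1**
Reactants: 1 2,3,4-trimethoxybenzaldehyde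
Product: 3 2,3,4-trimethoxyphenol, via 2,3,4-trimethoxyphenyl formate 2 (not isolated)
Conditions: 30% aq H2O2 (1.3 equiv), H2SO4 (cat.), MeOH, rt
Reagents that add atoms: hydrogen peroxide, OO
Why: In this acid-catalysed Dakin (Baeyer–Villiger type) oxidation the aryl group, activated by o- and p-OMe, migrates to oxygen, and the aryl formate is methanolysed in situ.

**Step 2**
Reactants: 3 2,3,4-trimethoxyphenol; 4 allyl bromide
Product: 5 1-(allyloxy)-2,3,4-trimethoxybenzene
Conditions: K2CO3, acetone, reflux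
Reagents that add atoms: none
Why: This is a Williamson ether synthesis of a phenoxide with a reactive allylic halide.

**Step 3**
Reactants: 5 1-(allyloxy)-2,3,4-trimethoxybenzene
Product: 7 6-allyl-2,3,4-trimethoxyphenol, via 6-allyl-2,3,4-trimethoxycyclohexa-2,4-dien-1-one 6 (not isolated)
Conditions: PhNEt2, 200 °C
Reagents that add atoms: none
Why: In this aromatic Claisen [3,3] rearrangement only C6 is an ortho position bearing H (C2 and the para C4 are blocked by OMe), so tautomerisation of the dienone gives one regioisomer.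

**Step 4**
Reactants: 7 6-allyl-2,3,4-trimethoxyphenol
Product: 8 2,3,4-trimethoxy-6-[(E)-prop-1-en-1-yl]phenol
Conditions: RuHCl(CO)(PPh3)3 (2 mol %), toluene, 90 °C
Reagents that add atoms: none
Why: Ru–H catalysed olefin isomerisation (hydrometalation/β-hydride elimination) moves the double bond into conjugation, and any Z isomer is harmless because the CH–CH3 end is lost in step 10.

**Step 5**
Reactants: 1 2,3,4-trimethoxybenzaldehyde
Product: 9 5-bromo-2,3,4-trimethoxybenzaldehyde
Conditions: NBS (1.05 equiv), MeCN, rt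
Reagents that add atoms: N-bromosuccinimide, O=C1CCC(=O)N1Br
Why: Electrophilic aromatic bromination goes to C5, which is ortho to 4-OMe, para to 2-OMe and meta to CHO, whereas C6 is ortho to the deactivating CHO.

**Step 6**
Reactants: 9 5-bromo-2,3,4-trimethoxybenzaldehyde
Product: 11 5-bromo-2,3,4-trimethoxyphenol, via 5-bromo-2,3,4-trimethoxyphenyl formate 10 (not isolated)
Conditions: 30% aq H2O2 (1.3 equiv), H2SO4 (cat.), MeOH, rt
Reagents that add atoms: hydrogen peroxide, OO
Why: The same acid-catalysed Dakin oxidation turns the aldehyde, now spent as a regiochemical director, into the oxygen that becomes one quinone carbonyl.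

**Step 7**
Reactants: 11 5-bromo-2,3,4-trimethoxyphenol
Product: 12 1-(benzyloxy)-5-bromo-2,3,4-trimethoxybenzene
Conditions: BnBr, K2CO3, DMF, rt
Reagents that add atoms: benzyl bromide, BrCc1ccccc1
Why: Williamson benzylation masks the one phenol that must later distinguish ring B from ring A, and benzyl survives BuLi at −78 °C, Pd(0), Ru carbenes and Ir/H2.

**Step 8**
Reactants: 12 1-(benzyloxy)-5-bromo-2,3,4-trimethoxybenzene; 13 2-bromoprop-2-en-1-ol
Product: 16 2-[5-(benzyloxy)-2,3,4-trimethoxyphenyl]prop-2-en-1-ol, via [5-(benzyloxy)-2,3,4-trimethoxyphenyl]lithium 14 (not isolated), via lithium [5-(benzyloxy)-2,3,4-trimethoxyphenyl]tri(propan-2-yloxy)borate 15 (not isolated)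
Conditions: n-BuLi, THF, −78 °C; B(Oi-Pr)3, −78 °C → rt; then 13, XPhos Pd G2 (2 mol %), 0.5 M aq K3PO4, 40 °C
Reagents that add atoms: none
Why: Fast Br/Li exchange and borate formation are followed by a one-pot Suzuki–Miyaura coupling, in which the triisopropyl borate resists protodeboronation and the vinyl bromide adds readily to Pd(0).

**Step 9**
Reactants: 8 2,3,4-trimethoxy-6-[(E)-prop-1-en-1-yl]phenol; 16 2-[5-(benzyloxy)-2,3,4-trimethoxyphenyl]prop-2-en-1-ol
Product: 17 1-({2-[5-(benzyloxy)-2,3,4-trimethoxyphenyl]prop-2-en-1-yl}oxy)-2,3,4-trimethoxy-6-[(E)-prop-1-en-1-yl]benzene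
Conditions: PPh3, DIAD, THF, 0 °C → rt
Reagents that add atoms: none
Why: This is a Mitsunobu etherification of a primary allylic alcohol with a phenol, and SN2 and SN2' attack on the 2-arylallyl unit give the same product.

**Step 10**
Reactants: 17 the diene ether
Product: 18 3-[5-(benzyloxy)-2,3,4-trimethoxyphenyl]-6,7,8-trimethoxy-2H-chromene
Conditions: Hoveyda–Grubbs II (5 mol %), 1,4-benzoquinone (10 mol %), toluene (0.01 M), 80 °C, Ar sparge
Reagents that add atoms: none
Why: In this ring-closing metathesis the catalyst loads on the propenyl arene and closes onto the tethered 1,1-disubstituted olefin, giving a strain-free conjugated six-membered ring while loss of propene drives the reaction.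

**Step 11**
Reactants: 18 the isoflav-3-ene
Product: 19 (3S)-3-[5-(benzyloxy)-2,3,4-trimethoxyphenyl]-6,7,8-trimethoxy-3,4-dihydro-2H-chromene
Conditions: [Ir(cod)(Cy2-ThrePHOX)]BArF (2 mol %), H2 (50 bar), CH2Cl2, rt
Reagents that add atoms: none
Why: Ir–N,P (Pfaltz type) asymmetric hydrogenation of an unfunctionalised trisubstituted cyclic olefin delivers H2 syn to one face of C3=C4 and sets C3 as (S), while aryl and benzyl ethers stay inert.

**Step 12**
Reactants: 19 the (3S)-isoflavan benzyl ether
Product: 21 abruquinone B, 2,3-dimethoxy-5-[(3S)-6,7,8-trimethoxy-3,4-dihydro-2H-chromen-3-yl]cyclohexa-2,5-diene-1,4-dione, via 2,3,4-trimethoxy-5-[(3S)-6,7,8-trimethoxy-3,4-dihydro-2H-chromen-3-yl]phenol 20 (not isolated)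
Conditions: H2 (1 atm), 10% Pd/C, EtOAc, rt; filter, concentrate; PhI(OAc)2 (1.1 equiv), MeCN–H2O 3:1, 0 °C
Reagents that add atoms: water, O
Why: After benzyl hydrogenolysis, hypervalent-iodine oxidation works by ligand exchange at the only phenol, so water attacks the para OMe-bearing carbon and MeOH is lost, while ring A stays untouched and the neutral, cold medium leaves C3 unchanged.

**Compound list**
1 | 2,3,4-trimethoxybenzaldehyde | COc1ccc(C=O)c(OC)c1OC | starting material
2 | 2,3,4-trimethoxyphenyl formate | COc1ccc(OC=O)c(OC)c1OC | intermediate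
3 | 2,3,4-trimethoxyphenol | COc1ccc(O)c(OC)c1OC | intermediate
4 | allyl bromide | C=CCBr | starting material
5 | 1-(allyloxy)-2,3,4-trimethoxybenzene | C=CCOc1ccc(OC)c(OC)c1OC | intermediate
6 | 6-allyl-2,3,4-trimethoxycyclohexa-2,4-dien-1-one (racemic) | C=CCC1C=C(OC)C(OC)=C(OC)C1=O | intermediate
7 | 6-allyl-2,3,4-trimethoxyphenol | C=CCc1cc(OC)c(OC)c(OC)c1O | intermediate
8 | 2,3,4-trimethoxy-6-[(E)-prop-1-en-1-yl]phenol | C/C=C/c1cc(OC)c(OC)c(OC)c1O | intermediate
9 | 5-bromo-2,3,4-trimethoxybenzaldehyde | COc1c(Br)cc(C=O)c(OC)c1OC | intermediate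
10 | 5-bromo-2,3,4-trimethoxyphenyl formate | COc1c(Br)cc(OC=O)c(OC)c1OC | intermediate
11 | 5-bromo-2,3,4-trimethoxyphenol | COc1c(Br)cc(O)c(OC)c1OC | intermediate
12 | 1-(benzyloxy)-5-bromo-2,3,4-trimethoxybenzene | COc1c(Br)cc(OCc2ccccc2)c(OC)c1OC | intermediate
13 | 2-bromoprop-2-en-1-ol | OCC(Br)=C | starting material
14 | [5-(benzyloxy)-2,3,4-trimethoxyphenyl]lithium | [Li]c1cc(OCc2ccccc2)c(OC)c(OC)c1OC | intermediate
15 | lithium [5-(benzyloxy)-2,3,4-trimethoxyphenyl]tri(propan-2-yloxy)borate | [Li+].CC(C)O[B-](OC(C)C)(OC(C)C)c1cc(OCc2ccccc2)c(OC)c(OC)c1OC | intermediate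
16 | 2-[5-(benzyloxy)-2,3,4-trimethoxyphenyl]prop-2-en-1-ol | C=C(CO)c1cc(OCc2ccccc2)c(OC)c(OC)c1OC | intermediate
17 | 1-({2-[5-(benzyloxy)-2,3,4-trimethoxyphenyl]prop-2-en-1-yl}oxy)-2,3,4-trimethoxy-6-[(E)-prop-1-en-1-yl]benzene | C/C=C/c1cc(OC)c(OC)c(OC)c1OCC(=C)c1cc(OCc2ccccc2)c(OC)c(OC)c1OC | intermediate
18 | 3-[5-(benzyloxy)-2,3,4-trimethoxyphenyl]-6,7,8-trimethoxy-2H-chromene | COc1cc2C=C(COc2c(OC)c1OC)c1cc(OCc2ccccc2)c(OC)c(OC)c1OC | intermediate
19 | (3S)-3-[5-(benzyloxy)-2,3,4-trimethoxyphenyl]-6,7,8-trimethoxy-3,4-dihydro-2H-chromene | COc1c(OC)c(OC)c(OCc2ccccc2)cc1[C@H]1COc2c(cc(OC)c(OC)c2OC)C1 | intermediate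
20 | 2,3,4-trimethoxy-5-[(3S)-6,7,8-trimethoxy-3,4-dihydro-2H-chromen-3-yl]phenol | COc1c(OC)c(OC)c(O)cc1[C@H]1COc2c(cc(OC)c(OC)c2OC)C1 | intermediate
21 | abruquinone B, (3S) | COC1=C(OC)C(=O)C([C@H]2COc3c(cc(OC)c(OC)c3OC)C2)=CC1=O | target

**Total step count:** 12

**Longest linear sequence:** 8 (steps 1–4, then 9–12; the branch 5–8, then 9–12, is equally long)

**Three steps most likely to fail**

**Step 10 (RCM to a trisubstituted olefin flanked by an ortho-substituted aryl group).**
- The fallback sets out from 8 and comes back at 18.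
- The pyran is closed before ring B is attached, so the metathesis only has to make a disubstituted olefin.
- Phenol 8 is alkylated with 4 (K2CO3, acetone) to 1-(allyloxy)-2,3,4-trimethoxy-6-[(E)-prop-1-en-1-yl]benzene F1.
- Grubbs II (2 mol %, CH2Cl2, 40 °C) then gives 6,7,8-trimethoxy-2H-chromene F2.
- Br2 in CH2Cl2 at −78 °C adds across the electron-rich styrene bond to give (±)-trans-3,4-dibromo-6,7,8-trimethoxy-3,4-dihydro-2H-chromene F3.
- KOt-Bu in THF removes the labile benzylic bromide together with H-3 to give 3-bromo-6,7,8-trimethoxy-2H-chromene F4.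
- Suzuki coupling of F4 with borate 15, made from 12 as in step 8, delivers 18.

**Step 11 (conversion and ee with the 2'-methoxy aryl group next to the olefin).**
- The fallback sets out from 18 and comes back at 20.
- Asymmetric catalysis is replaced by resolution.
- H2 over Pd/C in EtOAc saturates the olefin and cleaves the benzyl ether in one operation, giving racemic 2,3,4-trimethoxy-5-(6,7,8-trimethoxy-3,4-dihydro-2H-chromen-3-yl)phenol F5.
- Preparative SFC on an amylose-type chiral phase separates the (S)-enantiomer, which is 20, from 2,3,4-trimethoxy-5-[(3R)-6,7,8-trimethoxy-3,4-dihydro-2H-chromen-3-yl]phenol F6.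
- Phenol 20 is then oxidised as in the second half of step 12.

**Step 8 (protodeboronation or sluggish coupling of the electron-rich, ortho-substituted borate).**
- The fallback sets out from 14 (made from 12 with n-BuLi) and comes back at 16.
- The C–C bond is made by carbometalation of an alkyne instead of cross-coupling.
- Aryllithium 14 is transmetalated with MgBr2·OEt2 to [5-(benzyloxy)-2,3,4-trimethoxyphenyl]magnesium bromide F7.
- Propargyl alcohol is deprotonated separately with EtMgBr to bromomagnesium prop-2-yn-1-olate F8.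
- CuI (15 mol %, THF, rt) promotes alkoxide-directed anti-carbomagnesiation of F8 by F7, giving the chelate 4-[5-(benzyloxy)-2,3,4-trimethoxyphenyl]-2,5-dihydro-1,2-oxamagnesole F9.
- An aqueous NH4Cl quench of F9 releases 16.

**Further compounds**
F1 | step 10 | 1-(allyloxy)-2,3,4-trimethoxy-6-[(E)-prop-1-en-1-yl]benzene | C/C=C/c1cc(OC)c(OC)c(OC)c1OCC=C
F2 | step 10 | 6,7,8-trimethoxy-2H-chromene | COc1cc2C=CCOc2c(OC)c1OC
F3 | step 10 | (±)-trans-3,4-dibromo-6,7,8-trimethoxy-3,4-dihydro-2H-chromene (racemic, relative configuration shown) | COc1cc2[C@H](Br)[C@@H](Br)COc2c(OC)c1OC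
F4 | step 10 | 3-bromo-6,7,8-trimethoxy-2H-chromene | COc1cc2C=C(Br)COc2c(OC)c1OC
F5 | step 11 | racemic 2,3,4-trimethoxy-5-(6,7,8-trimethoxy-3,4-dihydro-2H-chromen-3-yl)phenol | COc1c(OC)c(OC)c(O)cc1C1COc2c(cc(OC)c(OC)c2OC)C1
F6 | step 11 | 2,3,4-trimethoxy-5-[(3R)-6,7,8-trimethoxy-3,4-dihydro-2H-chromen-3-yl]phenol | COc1c(OC)c(OC)c(O)cc1[C@@H]1COc2c(cc(OC)c(OC)c2OC)C1
F7 | step 8 | [5-(benzyloxy)-2,3,4-trimethoxyphenyl]magnesium bromide | Br[Mg]c1cc(OCc2ccccc2)c(OC)c(OC)c1OC
F8 | step 8 | bromomagnesium prop-2-yn-1-olate | C#CCO[Mg]Br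
F9 | step 8 | 4-[5-(benzyloxy)-2,3,4-trimethoxyphenyl]-2,5-dihydro-1,2-oxamagnesole | COc1c(OC)c(OC)c(OCc2ccccc2)cc1C1=C[Mg]OC1
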